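Readings and results were generated by integration for substances that don't exist; the scatter is artificial.

In a one-step world, substrate runs to target on a first-order clock, and the yield at a fixed time ignores the charge. I defend that world for this flask. Tom answers that substrate + target ⇌ idle adduct is second-order, and that the charges asked span a factor of 18.8.

| flask | substrate | remark | time |
|---|---|---|---|
| grey | 0.088 M | run made earlier |  |
| birch | 0.080 M |  | 4.0 min |
| alder | 0.20 M |  | 4.0 min |
| oak | 0.40 M |  | 4.0 min |
| larch | 0.80 M |  | 4.0 min |
| elm | 1.5 M |  | 4.0 min |

grey run (percent of the substrate charged)

| time / min | target / % | substrate / % |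
|---|---|---|
| 0.200 | 12.9 | 11.7 |
| 0.417 | 17.9 | 6.3 |
| 1.00 | 28.5 | 5.5 |
| 2.50 | 38.0 | 2.5 |

(scatter of a reading: 0.5 percentage points)

- a species is counted by the substrate in it: one idle adduct counts as two
- amounts and yields of target count idle adduct too
- the numbers in the tables scatter with a standard deviation of 0.5 percentage points
- steps that have been proposed: target <-> isomer of the product B; substrate <-> target; substrate <-> dormant form; isomer of the product A <-> substrate; substrate + target <-> idle adduct; target <-> isomer of the product A
- in an amount of target, one idle adduct counts as one target
- "hardly changes" means that all values lie within two and a half points (for a concentration: within two and a half percent of the largest)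

- amount of target at the end, in percent of the substrate charged for birch, alder, oak, larch, elm, in this order
- how the row runs (falls all the way / falls, then rises / rises all the way / rises, then falls / hardly changes)

My reply is that the pairing meets [substrate] as it stands, not as it was charged. At 2.50 min, grey holds 38.0% target over 2.5% substrate, a ratio of 15.2. This is the turnover count, target counted per unit of substrate standing at that moment. It is a reading, and the substrate in it carries a scatter of 0.5 percentage points.

So in grey at that time less substrate stands than target. If the shares carry over, [substrate] in elm at that time is 0.0375 M, below the 0.088 M grey started from. Tom objects that the carrying over is the point in dispute, and that grey has no adduct column.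

For my number, grey's gain of target decays with a constant of 1.01 /min. Carrying that decay on to 4.0 min adds 2.3 points, so I write 40.3% for birch and for elm alike.

Tom's forecast reads 45%, 43.5%, 41%, 37%, 33%, so the row falls all the way: "I expect a gradual fall throughout".

The flask gives 39.8%, 39.9%, 40.0%, 40.1%, 40.3%, and the row hardly changes.

    target ⇌ isomer of the product B (K = 2.00, k = 0.00261 /s)
    substrate ⇌ target (K = 19.6, k = 0.0242 /s)
    substrate ⇌ dormant form (K = 1.20, k = 0.00218 /s)
    isomer of the product A ⇌ substrate (k = 0.0150 /s)
    substrate + target ⇌ idle adduct, settled at all times (K = 1.31 /M)
    target ⇌ isomer of the product A (K = 0.630, k = 0.00280 /s)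

Tom's view holds for the adduct itself: at 4.00 min idle adduct goes from 0.242% in birch to 4.24% in elm, a factor of 17.5. The turnover count, 15.2 in grey, comes to 13.7 at the end of birch and 14.3 at the end of elm. At that count, [substrate] in elm stood at 0.0424 M.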